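The 3(2H)-furanone ring (O–C10–C1(=O)–C2H=C3) is a cyclodehydrated 4-hydroxy-2-ynone, so C1–C2 is brought in as an acetylene linchpin. In one flask, ethynylmagnesium bromide adds to a chiral acetyl aminal (chelation sets C10), the resulting acetylide acylates a Weinreb amide carrying C3–C7, and amine/acid treatment closes the furanone. Bonds C1–C10 and C2–C3 thus form together from two open-chain pieces. After one-carbon homologation at C9, the ten-membered carbocycle and the trans α-methylene lactone are closed late by a chromium Barbier reaction (C7–C8).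

Key step: step 5

Remark: positions follow germacranolide numbering (C1 furanone C=O, C2 =CH, C3 O–C=, C4 CHMe, C5 CHOH, C6 CH–O-isobutyrate, C7, C8 lactone CH–O, C9 CH2, C10 quaternary C–O, C11–C13 methylene lactone); the sense of induction of the keto aminal is assumed to follow the Mukaiyama chelate model, which is why the (R)-diamine is chosen.

Step 1
Reactants: 1 (R)-2-(anilinomethyl)pyrrolidine; 2 methylglyoxal (40% aqueous)
Product: 3 1-[(3S,7aR)-2-phenylhexahydro-1H-pyrrolo[1,2-c]imidazol-3-yl]ethan-1-one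
Conditions: toluene, 4 Å MS, rt
Reagents that add atoms: none
Why: Condensation (aminal formation) of the diamine with the more electrophilic aldehyde carbonyl of methylglyoxal closes the cis-fused bicyclic aminal, and the acetyl group should settle on the convex face under thermodynamic control (Mukaiyama-type keto aminal).

Step 2
Reactants: 4 (S)-4-benzyl-3-propanoyl-1,3-oxazolidin-2-one; 5 (S)-2,2-dimethyl-1,3-dioxolane-4-carbaldehyde
Product: 6 (S)-4-benzyl-3-[(2S,3S)-3-[(4S)-2,2-dimethyl-1,3-dioxolan-4-yl]-3-hydroxy-2-methylpropanoyl]-1,3-oxazolidin-2-one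
Conditions: Bu2BOTf, iPr2NEt, CH2Cl2, −78 → 0 °C; then pH 7 buffer, MeOH, H2O2, 0 °C
Reagents that add atoms: none
Why: Evans syn-aldol reaction through the Z-boron enolate and a Zimmerman–Traxler transition state should set C4 and C5 (both S) under auxiliary control, which overrides the weak bias of the α-alkoxy aldehyde, while C6 comes unchanged from 5.

Step 3
Reactants: 6 aldol adduct
Product: 7 (2S,3S)-3-[(4S)-2,2-dimethyl-1,3-dioxolan-4-yl]-3-hydroxy-N-methoxy-N,2-dimethylpropanamide
Conditions: MeONHMe·HCl, AlMe3, CH2Cl2, −15 → 0 °C; Rochelle salt work-up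
Reagents that add atoms: N,O-dimethylhydroxylamine hydrochloride, CNOC.Cl
Why: Weinreb transamidation with the aluminium amide, assisted by the free β-hydroxyl, removes the auxiliary without touching the stereocentres.

Step 4
Reactants: 7 hydroxy Weinreb amide
Product: 8 (2S,3S)-3-[(tert-butyldimethylsilyl)oxy]-3-[(4S)-2,2-dimethyl-1,3-dioxolan-4-yl]-N-methoxy-N,2-dimethylpropanamide
Conditions: TBSOTf, 2,6-lutidine, CH2Cl2, −78 → 0 °C
Reagents that add atoms: tert-butyldimethylsilyl triflate, CC(C)(C)[Si](C)(C)OS(=O)(=O)C(F)(F)F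
Why: Silylation of the secondary alcohol with the silyl triflate (protection) so that the C5 oxygen survives the organometallic and oxidation steps.

Step 5
Reactants: 3 acetyl aminal; 9 ethynylmagnesium bromide; 8 silylated Weinreb amide
Product: 13 (2R)-5-[(2S,3S)-3-[(tert-butyldimethylsilyl)oxy]-3-[(4S)-2,2-dimethyl-1,3-dioxolan-4-yl]propan-2-yl]-2-methyl-3-oxo-2,3-dihydrofuran-2-carbaldehyde, via propargylic alkoxide 10 (not isolated), via hydroxy ynone 11 (not isolated), via diethylamino enone 12 (not isolated)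
Conditions: 9 and 3 (1.5 equiv each), THF/Et2O, −78 °C; n-BuLi (1.5 equiv), −78 → −20 °C; 8 (1.0 equiv), −78 → 0 °C; EtOH, Et2NH, rt; 1 M HCl, THF, 0 °C
Reagents that add atoms: water, O
Why: Ethynylmagnesium bromide should add to ketone 3 through a five-membered magnesium chelate between the carbonyl oxygen and the pyrrolidine nitrogen of the aminal, so that the alkynyl group enters from the face opposite the N-phenyl nitrogen and makes the C1–C10 bond; n-BuLi then metalates the terminal alkyne and the acetylide acylates Weinreb amide 8 through its stable chelated tetrahedral adduct, making the C2–C3 bond and giving ynone 11 on quench. Diethylamine adds to C1 (the β-carbon of the ynone) to give enaminone 12, and aqueous acid hydrolyses it to the 1,3-diketone, whose C10 hydroxyl attacks the C3 carbonyl and loses water to give the 3(2H)-furanone, while the same acid cleaves the aminal to the C9 aldehyde and releases the diamine for recovery. The closest known reaction types are the Mukaiyama keto-aminal Grignard addition, the Weinreb ketone synthesis with acetylides and the amine-mediated cyclisation of 4-hydroxy-2-ynones to 3(2H)-furanones, here run in one flask. Only the furanone ring closes in this step, in a 5-exo-trig attack of the C10 oxygen on C3 followed by dehydration. C10 is the only new stereocentre (2S in 10, which is the 10R configuration of the target once C1 is a carbonyl) and is controlled by the aminal auxiliary. The step needs face selectivity at the ketone, single addition at the amide and amine attack at C1 rather than C3; these should be secured by the rigid chelate, the N-methoxy chelate and the polarity of the ynone, and C4 should not epimerise because acetylides and diethylamine are weak bases.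

Step 6
Reactants: 13 furanone aldehyde
Product: 14 (2R)-5-[(2S,3S)-3-[(tert-butyldimethylsilyl)oxy]-3-[(4S)-2,2-dimethyl-1,3-dioxolan-4-yl]propan-2-yl]-2-(2-methoxyethenyl)-2-methylfuran-3(2H)-one (E/Z mixture)
Conditions: MeOCH2PPh3Cl, KHMDS, THF, −78 → 0 °C
Reagents that add atoms: (methoxymethyl)triphenylphosphonium chloride, COC[P+](c1ccccc1)(c1ccccc1)c1ccccc1.[Cl-]
Why: Wittig methoxymethylenation homologates the non-enolisable C9 aldehyde by one carbon to the enol ether of the C8 aldehyde; at −78 °C addition to the aldehyde should outrun deprotonation at C4 of the furanone.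

Step 7
Reactants: 14 enol ether
Product: 15 (2R)-5-[(2S,3S,4S)-3-[(tert-butyldimethylsilyl)oxy]-4,5-dihydroxypentan-2-yl]-2-(2,2-dimethoxyethyl)-2-methylfuran-3(2H)-one
Conditions: PPTS (cat.), MeOH, rt → 40 °C
Reagents that add atoms: methanol, CO
Why: Acid-catalysed addition of methanol converts the enol ether into the dimethyl acetal and transketalisation removes the terminal acetonide, while the hindered secondary TBS ether should be stable to PPTS.

Step 8
Reactants: 15 diol acetal
Product: 17 (2S,3S,4S)-3-[(tert-butyldimethylsilyl)oxy]-4-[(2R)-2-(2,2-dimethoxyethyl)-2-methyl-3-oxo-2,3-dihydrofuran-5-yl]-1-hydroxypentan-2-yl 2-methylpropanoate, via cyclic orthoester 16 (not isolated)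
Conditions: iPrC(OMe)3, CSA (cat.), CH2Cl2, rt; then AcOH/H2O (9:1), 0 °C
Reagents that add atoms: trimethyl orthoisobutyrate, COC(OC)(OC)C(C)C; water, O
Why: The diol forms a cyclic orthoester whose kinetically controlled acidic hydrolysis should open the hemi-orthoester towards the ester of the secondary oxygen (O6), leaving the primary C7 hydroxyl free (orthoester method for selective acylation of 1,2-diols).

Step 9
Reactants: 17 primary alcohol
Product: 18 (2R,3S,4S)-3-[(tert-butyldimethylsilyl)oxy]-4-[(2R)-2-(2,2-dimethoxyethyl)-2-methyl-3-oxo-2,3-dihydrofuran-5-yl]-1-oxopentan-2-yl 2-methylpropanoate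
Conditions: Dess–Martin periodinane, CH2Cl2, 0 °C → rt
Reagents that add atoms: none
Why: Dess–Martin oxidation turns the primary alcohol into the C7 aldehyde under near-neutral conditions that should not epimerise the α-acyloxy centre C6.

Step 10
Reactants: 18 α-acyloxy aldehyde; 19 methyl acrylate
Product: 20 methyl (4S,5S,6S)-5-[(tert-butyldimethylsilyl)oxy]-6-[(2R)-2-(2,2-dimethoxyethyl)-2-methyl-3-oxo-2,3-dihydrofuran-5-yl]-3-hydroxy-2-methylidene-4-[(2-methylpropanoyl)oxy]heptanoate (C3 epimers)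
Conditions: 19 (excess), DABCO (0.5 equiv), MeOH, rt
Reagents that add atoms: none
Why: Morita–Baylis–Hillman reaction in which the DABCO-derived enolate of methyl acrylate adds to the activated α-acyloxy aldehyde; the new carbinol centre (C7) forms as a mixture that is erased in step 11.

Step 11
Reactants: 20 Baylis–Hillman adduct
Product: 21 methyl (2Z,4S,5S,6S)-2-(bromomethyl)-5-[(tert-butyldimethylsilyl)oxy]-6-[(2R)-2-(2,2-dimethoxyethyl)-2-methyl-3-oxo-2,3-dihydrofuran-5-yl]-4-[(2-methylpropanoyl)oxy]hept-2-enoate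
Conditions: NBS, Me2S, CH2Cl2, 0 °C → rt
Reagents that add atoms: N-bromosuccinimide, O=C1CCC(=O)N1Br
Why: Corey–Kim-type activation of the allylic alcohol and SN2' attack of bromide (allylic transposition) should give the thermodynamically preferred (Z)-2-(bromomethyl)enoate from both epimers of 20.

Step 12
Reactants: 21 allylic bromide acetal
Product: 22 methyl (2Z,4S,5S,6S)-2-(bromomethyl)-5-[(tert-butyldimethylsilyl)oxy]-6-[(2R)-2-methyl-3-oxo-2-(2-oxoethyl)-2,3-dihydrofuran-5-yl]-4-[(2-methylpropanoyl)oxy]hept-2-enoate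
Conditions: PPTS, acetone/H2O (9:1), 45 °C
Reagents that add atoms: water, O
Why: Mild acid-catalysed acetal hydrolysis frees the C8 aldehyde without cleaving the TBS ether, the allylic bromide or the esters, and avoids the base that would open the furanone by β-elimination.

Step 13
Reactants: 22 bromo aldehyde
Product: 24 5-O-TBS ether of the target (4S,5S,6S,7R,8S,10R), via seco hydroxy ester 23 (not isolated)
Conditions: CrCl2 (8 equiv), THF, 0.003 M, rt; then PPTS (cat.), CH2Cl2, rt
Reagents that add atoms: none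
Why: Intramolecular Nozaki–Hiyama-type Barbier allylation in which the allylchromium(III) species attacks the C8 aldehyde through its γ-carbon C7 in a chair transition state and the alkoxide then lactonises onto the methyl ester; the anti adduct (trans-fused lactone, 7R,8S) is expected from the equilibrating allylchromium, with the aldehyde face dictated by the C6 acyloxy group and the rigid furanone bridge.

Step 14
Reactants: 24 silyl ether
Product: 25 target CNP0141385.1
Conditions: HF·pyridine, pyridine/THF, 0 °C → rt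
Reagents that add atoms: none
Why: Fluoride-mediated desilylation under slightly acidic buffered conditions frees the C5 hydroxyl while avoiding acyl migration from O6 and conjugate addition to the methylene lactone.

Compound list
1 | (R)-2-(anilinomethyl)pyrrolidine | c1ccc(cc1)NC[C@H]1CCCN1 | starting material
2 | methylglyoxal (2-oxopropanal) | CC(=O)C=O | starting material
3 | 1-[(3S,7aR)-2-phenylhexahydro-1H-pyrrolo[1,2-c]imidazol-3-yl]ethan-1-one | CC(=O)[C@@H]1N(c2ccccc2)C[C@H]2CCCN12 | intermediate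
4 | (S)-4-benzyl-3-propanoyl-1,3-oxazolidin-2-one | CCC(=O)N1[C@@H](Cc2ccccc2)COC1=O | starting material
5 | (S)-2,2-dimethyl-1,3-dioxolane-4-carbaldehyde | O=C[C@@H]1COC(C)(C)O1 | starting material
6 | (S)-4-benzyl-3-[(2S,3S)-3-[(4S)-2,2-dimethyl-1,3-dioxolan-4-yl]-3-hydroxy-2-methylpropanoyl]-1,3-oxazolidin-2-one | O=C1OC[C@H](Cc2ccccc2)N1C(=O)[C@@H](C)[C@H](O)[C@@H]1COC(C)(C)O1 | intermediate
7 | (2S,3S)-3-[(4S)-2,2-dimethyl-1,3-dioxolan-4-yl]-3-hydroxy-N-methoxy-N,2-dimethylpropanamide | CON(C)C(=O)[C@@H](C)[C@H](O)[C@@H]1COC(C)(C)O1 | intermediate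
8 | (2S,3S)-3-[(tert-butyldimethylsilyl)oxy]-3-[(4S)-2,2-dimethyl-1,3-dioxolan-4-yl]-N-methoxy-N,2-dimethylpropanamide | CON(C)C(=O)[C@@H](C)[C@H](O[Si](C)(C)C(C)(C)C)[C@@H]1COC(C)(C)O1 | intermediate
9 | ethynylmagnesium bromide | C#C[Mg]Br | starting material
10 | (2S)-2-[(3S,7aR)-2-phenylhexahydro-1H-pyrrolo[1,2-c]imidazol-3-yl]but-3-yn-2-ol (magnesium alkoxide in the flask) | C#C[C@](C)(O)[C@@H]1N(c2ccccc2)C[C@H]2CCCN12 | intermediate (not isolated)
11 | (2S,6S,7S)-7-[(tert-butyldimethylsilyl)oxy]-7-[(4S)-2,2-dimethyl-1,3-dioxolan-4-yl]-2-hydroxy-6-methyl-2-[(3S,7aR)-2-phenylhexahydro-1H-pyrrolo[1,2-c]imidazol-3-yl]hept-3-yn-5-one | O=C(C#C[C@](C)(O)[C@@H]1N(c2ccccc2)C[C@H]2CCCN12)[C@@H](C)[C@H](O[Si](C)(C)C(C)(C)C)[C@@H]1COC(C)(C)O1 | intermediate (not isolated)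
12 | (2S,6S,7S)-3-(diethylamino)hept-3-en-5-one analogue of 11 (β-diethylamino enone, alkene geometry not defined) | CCN(CC)C(=CC(=O)[C@@H](C)[C@H](O[Si](C)(C)C(C)(C)C)[C@@H]1COC(C)(C)O1)[C@](C)(O)[C@@H]1N(c2ccccc2)C[C@H]2CCCN12 | intermediate (not isolated)
13 | (2R)-5-[(2S,3S)-3-[(tert-butyldimethylsilyl)oxy]-3-[(4S)-2,2-dimethyl-1,3-dioxolan-4-yl]propan-2-yl]-2-methyl-3-oxo-2,3-dihydrofuran-2-carbaldehyde | O=C[C@@]1(C)OC(=CC1=O)[C@@H](C)[C@H](O[Si](C)(C)C(C)(C)C)[C@@H]1COC(C)(C)O1 | intermediate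
14 | (2R)-5-[(2S,3S)-3-[(tert-butyldimethylsilyl)oxy]-3-[(4S)-2,2-dimethyl-1,3-dioxolan-4-yl]propan-2-yl]-2-(2-methoxyethenyl)-2-methylfuran-3(2H)-one (E/Z mixture) | COC=C[C@@]1(C)OC(=CC1=O)[C@@H](C)[C@H](O[Si](C)(C)C(C)(C)C)[C@@H]1COC(C)(C)O1 | intermediate
15 | (2R)-5-[(2S,3S,4S)-3-[(tert-butyldimethylsilyl)oxy]-4,5-dihydroxypentan-2-yl]-2-(2,2-dimethoxyethyl)-2-methylfuran-3(2H)-one | COC(OC)C[C@@]1(C)OC(=CC1=O)[C@@H](C)[C@H](O[Si](C)(C)C(C)(C)C)[C@@H](O)CO | intermediate
16 | cyclic orthoester of 15: the 4,5-diol closed as a 2-methoxy-2-(propan-2-yl)-1,3-dioxolane (orthoester carbon not defined) | COC(OC)C[C@@]1(C)OC(=CC1=O)[C@@H](C)[C@H](O[Si](C)(C)C(C)(C)C)[C@@H]1COC(OC)(C(C)C)O1 | intermediate (not isolated)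
17 | (2S,3S,4S)-3-[(tert-butyldimethylsilyl)oxy]-4-[(2R)-2-(2,2-dimethoxyethyl)-2-methyl-3-oxo-2,3-dihydrofuran-5-yl]-1-hydroxypentan-2-yl 2-methylpropanoate | COC(OC)C[C@@]1(C)OC(=CC1=O)[C@@H](C)[C@H](O[Si](C)(C)C(C)(C)C)[C@@H](OC(=O)C(C)C)CO | intermediate
18 | (2R,3S,4S)-3-[(tert-butyldimethylsilyl)oxy]-4-[(2R)-2-(2,2-dimethoxyethyl)-2-methyl-3-oxo-2,3-dihydrofuran-5-yl]-1-oxopentan-2-yl 2-methylpropanoate | COC(OC)C[C@@]1(C)OC(=CC1=O)[C@@H](C)[C@H](O[Si](C)(C)C(C)(C)C)[C@@H](OC(=O)C(C)C)C=O | intermediate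
19 | methyl acrylate | C=CC(=O)OC | starting material
20 | methyl (4S,5S,6S)-5-[(tert-butyldimethylsilyl)oxy]-6-[(2R)-2-(2,2-dimethoxyethyl)-2-methyl-3-oxo-2,3-dihydrofuran-5-yl]-3-hydroxy-2-methylidene-4-[(2-methylpropanoyl)oxy]heptanoate (C3 epimers) | COC(OC)C[C@@]1(C)OC(=CC1=O)[C@@H](C)[C@H](O[Si](C)(C)C(C)(C)C)[C@@H](OC(=O)C(C)C)C(O)C(=C)C(=O)OC | intermediate
21 | methyl (2Z,4S,5S,6S)-2-(bromomethyl)-5-[(tert-butyldimethylsilyl)oxy]-6-[(2R)-2-(2,2-dimethoxyethyl)-2-methyl-3-oxo-2,3-dihydrofuran-5-yl]-4-[(2-methylpropanoyl)oxy]hept-2-enoate | COC(OC)C[C@@]1(C)OC(=CC1=O)[C@@H](C)[C@H](O[Si](C)(C)C(C)(C)C)[C@@H](OC(=O)C(C)C)/C=C(\CBr)C(=O)OC | intermediate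
22 | methyl (2Z,4S,5S,6S)-2-(bromomethyl)-5-[(tert-butyldimethylsilyl)oxy]-6-[(2R)-2-methyl-3-oxo-2-(2-oxoethyl)-2,3-dihydrofuran-5-yl]-4-[(2-methylpropanoyl)oxy]hept-2-enoate | O=CC[C@@]1(C)OC(=CC1=O)[C@@H](C)[C@H](O[Si](C)(C)C(C)(C)C)[C@@H](OC(=O)C(C)C)/C=C(\CBr)C(=O)OC | intermediate
23 | ring-closed seco-lactone (4S,5S,6S,7R,8S,10R): ten-membered carbocycle with free 8-OH, C11 carrying =CH2 and CO2Me, 5-O-TBS, 6-O-isobutyryl (chromium alkoxide in the flask) | C=C(C(=O)OC)[C@@H]1[C@@H](O)C[C@@]2(C)OC(=CC2=O)[C@@H](C)[C@H](O[Si](C)(C)C(C)(C)C)[C@H]1OC(=O)C(C)C | intermediate (not isolated)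
24 | 5-O-(tert-butyldimethylsilyl) ether of the target (4S,5S,6S,7R,8S,10R) | C=C1C(=O)O[C@H]2C[C@@]3(C)OC(=CC3=O)[C@@H](C)[C@H](O[Si](C)(C)C(C)(C)C)[C@@H](OC(=O)C(C)C)[C@H]12 | intermediate
25 | CNP0141385.1, (4S,5S,6S,7R,8S,10R)-5-hydroxy-6-(2-methylpropanoyloxy)-1-oxo-3,10-epoxygermacra-2,11(13)-dien-12,8-olide | C=C1C(=O)O[C@H]2C[C@@]3(C)OC(=CC3=O)[C@@H](C)[C@H](O)[C@@H](OC(=O)C(C)C)[C@H]12 | target

Total step count: 14
Longest linear sequence: 13 steps (steps 2–14, from 4 and 5); step 1 is a one-step branch that joins at step 5.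

Steps most likely to fail

1. Step 5 (key step). What may go wrong: erosion of face selectivity at the ketone if the magnesium chelate is broken up by the ether solvent; incomplete second metalation or proton transfer that returns 10; base-induced elimination of the silyloxy group from ynone 11. Fallback: the one-flask sequence is split and moved to the aldehyde oxidation level. Setting out from 3 and 8, only the first stage is run and alcohol 10 is isolated. Amide 8 is reduced with DIBAL-H to (2S,3S)-3-[(tert-butyldimethylsilyl)oxy]-3-[(4S)-2,2-dimethyl-1,3-dioxolan-4-yl]-2-methylpropanal F1. The dilithio derivative of 10 (n-BuLi, 2 equiv, THF, −78 °C) is added to F1 to give the propargylic diol F2. MnO2 then oxidises the secondary propargylic alcohol of F2 to ynone 11, where the route is rejoined (Et2NH, then HCl, should give 13).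

2. Step 13. What may go wrong: reaction through the syn manifold to the cis-fused lactone (8-epimer), attack on the wrong aldehyde face, oligomerisation at the dilution used, and β-elimination that opens the furanone from the β-alkoxy aldehyde. Fallback: ring closure and lactone formation are separated. Setting out from 22, indium powder in THF/aqueous NH4Cl at high dilution should give the ring-closed hydroxy ester. If this is the 8-epimeric hydroxy ester F3, the methyl ester is cleaved with Me3SnOH to the hydroxy acid F4, and Mitsunobu lactonisation (PPh3, DIAD) closes the lactone with inversion at C8, coming back to the route at 24.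

3. Step 6. What may go wrong: loss of the formyl group by retro-Claisen-type cleavage (the leaving group is an aromatic 3-oxidofuran), or deprotonation at C4 followed by elimination of the silyloxy group. Fallback: non-basic homologation in two steps. Setting out from 13, Takai methylenation (CH2I2, Zn, Ti(OiPr)4) should give the 2-ethenyl furanone F5. Aldehyde-selective Wacker oxidation (PdCl2(PhCN)2, CuCl2, AgNO2, O2, t-BuOH/MeNO2) then gives the homologous aldehyde F6. PPTS, MeOH and HC(OMe)3 convert F6 into 15, where the route is rejoined.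

Further compounds
F1 | step 5 | (2S,3S)-3-[(tert-butyldimethylsilyl)oxy]-3-[(4S)-2,2-dimethyl-1,3-dioxolan-4-yl]-2-methylpropanal | O=C[C@@H](C)[C@H](O[Si](C)(C)C(C)(C)C)[C@@H]1COC(C)(C)O1
F2 | step 5 | (2S,6R,7S)-7-[(tert-butyldimethylsilyl)oxy]-7-[(4S)-2,2-dimethyl-1,3-dioxolan-4-yl]-6-methyl-2-[(3S,7aR)-2-phenylhexahydro-1H-pyrrolo[1,2-c]imidazol-3-yl]hept-3-yne-2,5-diol (C5 epimers) | O[C@@](C)(C#CC(O)[C@@H](C)[C@H](O[Si](C)(C)C(C)(C)C)[C@@H]1COC(C)(C)O1)[C@@H]1N(c2ccccc2)C[C@H]2CCCN12
F3 | step 13 | 8-epimer of seco-lactone 23 (syn adduct, methyl ester) | C=C(C(=O)OC)[C@@H]1[C@H](O)C[C@@]2(C)OC(=CC2=O)[C@@H](C)[C@H](O[Si](C)(C)C(C)(C)C)[C@H]1OC(=O)C(C)C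
F4 | step 13 | carboxylic acid of F3 (8-epi hydroxy acid) | C=C(C(=O)O)[C@@H]1[C@H](O)C[C@@]2(C)OC(=CC2=O)[C@@H](C)[C@H](O[Si](C)(C)C(C)(C)C)[C@H]1OC(=O)C(C)C
F5 | step 6 | (2R)-5-[(2S,3S)-3-[(tert-butyldimethylsilyl)oxy]-3-[(4S)-2,2-dimethyl-1,3-dioxolan-4-yl]propan-2-yl]-2-ethenyl-2-methylfuran-3(2H)-one | C=C[C@@]1(C)OC(=CC1=O)[C@@H](C)[C@H](O[Si](C)(C)C(C)(C)C)[C@@H]1COC(C)(C)O1
F6 | step 6 | 2-[(2R)-5-[(2S,3S)-3-[(tert-butyldimethylsilyl)oxy]-3-[(4S)-2,2-dimethyl-1,3-dioxolan-4-yl]propan-2-yl]-2-methyl-3-oxo-2,3-dihydrofuran-2-yl]acetaldehyde | O=CC[C@@]1(C)OC(=CC1=O)[C@@H](C)[C@H](O[Si](C)(C)C(C)(C)C)[C@@H]1COC(C)(C)O1
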